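**Retrosynthetic overview** (enone ring numbered C1 = C=O, C2 = carbon bearing CH(CH3)CO2H, C3 = carbon bearing the trimethylcyclohexyl group through its quaternary carbon C1', C6 = carbon bearing CH2OCHO)
1. Last bonds: O-formyl, then C6–CH2OH by catalytic asymmetric hydroxymethylation of enone acid 16, so the epimerizable C6 centre is made at the end.
2. C2–CH(CH3)CO2H by Ireland–Claisen shift from a C4 allylic propanoate (11); the shift also deletes the C4 oxygen, and ketal hydrolysis then gives the C1 ketone and the C2=C3 enone.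
3. The cyclohexenone ring is a dearomatized benzene: PhI(OAc)2/MeOH turns phenol 7 into quinone monoketal 8 (C4 ketone, C1 ketal).
4. Key disconnection C3–C1': aromatic Claisen rearrangement of aryl cyclohexenyl ether 4. Enabling feature: C1' lies in a 1,3,3-trimethylcyclohexane ring that maps onto isophorone, so it can be the methyl-bearing terminus of a cyclohex-2-enyl ether; C3 is flanked by C4, a CH2 para to the C1 carbonyl, which can carry the temporary ether oxygen of a 4-methoxyphenyl ring.
5. Ring order: no ring is built; both six-membered rings are bought (isophorone, 4-iodoanisole) and the arene is taken benzene → cyclohexadienone → cyclohexenone after the key step.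

Key step: step 3

Assumption: step 12 is written for the ligand enantiomer that delivers formaldehyde to the face that gives (5S); this choice would be fixed on the silyl dienol ether of 3-methylcyclohex-2-enone.

Step 1
Reactants: 1 isophorone (3,5,5-trimethylcyclohex-2-en-1-one)
Product: 2 (1S)-3,5,5-trimethylcyclohex-2-en-1-ol
Conditions: (R)-Me-CBS (10 mol %), BH3·SMe2 (0.7 equiv), THF, −20 °C; MeOH
Reagents that add atoms: none
Why: Corey–Bakshi–Shibata reduction, in which the (R)-oxazaborolidine should deliver hydride to the face defined by treating the trisubstituted alkenyl arm as the large group (as for other cyclohex-2-enones), setting the (S)-carbinol.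

Step 2
Reactants: 2 (1S)-3,5,5-trimethylcyclohex-2-en-1-ol; 3 4-iodoanisole
Product: 4 1-methoxy-4-{[(1S)-3,5,5-trimethylcyclohex-2-en-1-yl]oxy}benzene
Conditions: CuI (10 mol %), 3,4,7,8-tetramethyl-1,10-phenanthroline (20 mol %), Cs2CO3 (2 equiv), toluene, 90 °C
Reagents that add atoms: none
Why: Copper-catalysed Ullmann-type O-arylation of a secondary alcohol forms the aryl–O bond and leaves the carbinol C–O bond untouched, so the (S) configuration is retained and no substitution is needed at the hindered allylic carbon.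

Step 3
Reactants: 4 1-methoxy-4-{[(1S)-3,5,5-trimethylcyclohex-2-en-1-yl]oxy}benzene
Product: 6 4-methoxy-2-[(1R)-1,5,5-trimethylcyclohex-2-en-1-yl]phenol, via ortho-dienone 5 (not isolated)
Conditions: PhNEt2, 185 °C, sealed tube, Ar
Reagents that add atoms: none
Why: Thermal aromatic (ortho) Claisen rearrangement: a concerted suprafacial [3,3] shift moves the methyl-bearing allyl terminus from oxygen to the ortho carbon, and dienone 5 then enolizes to the phenol, which makes the step irreversible. The closest known reaction type is the thermal ortho-Claisen of aryl 3,3-disubstituted allyl and aryl cyclohex-2-enyl ethers, which builds benzylic quaternary carbons with 1,3-chirality transfer. No ring is closed; only the six-membered pericyclic array is passed through. The new quaternary centre is controlled by the C–O stereocentre of 4, because the aryl carbon can only reach the ring face that carried the oxygen, so the (1S)-ether should give the (1R)-cyclohexenyl centre (the (1S)-cyclohexyl centre of the target after hydrogenation). The step needs the [3,3] shift to win over ionization or elimination to a diene, which the neutral basic solvent, the absence of Lewis acid and the para-methoxy group favour; ortho regioselectivity is automatic because both ortho positions of the 4-methoxyphenyl ring are equivalent. Bond formation inside a cyclic transition state is what should overcome the 1,3-diaxial methyl group that slows intermolecular attack at this carbon of the isophorone skeleton.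

Step 4
Reactants: 6 4-methoxy-2-[(1R)-1,5,5-trimethylcyclohex-2-en-1-yl]phenol
Product: 7 4-methoxy-2-[(1S)-1,3,3-trimethylcyclohexyl]phenol
Conditions: H2 (1 atm), 10% Pd/C, EtOAc, rt
Reagents that add atoms: none
Why: Heterogeneous hydrogenation of the only non-aromatic C=C bond; the quaternary centre is untouched and its descriptor changes from R to S only because CH=CH becomes CH2–CH2.

Step 5
Reactants: 7 4-methoxy-2-[(1S)-1,3,3-trimethylcyclohexyl]phenol
Product: 8 4,4-dimethoxy-2-[(1S)-1,3,3-trimethylcyclohexyl]cyclohexa-2,5-dien-1-one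
Conditions: PhI(OAc)2 (1.1 equiv), MeOH, 0 °C; NaHCO3
Reagents that add atoms: methanol, CO
Why: Oxidative dearomatization of a para-methoxyphenol to a quinone monoketal with an iodine(III) reagent, in which methanol adds at the methoxy-bearing carbon so that the former phenol carbon becomes the ketone (C4) and the anisole carbon the ketal (C1).

Step 6
Reactants: 8 4,4-dimethoxy-2-[(1S)-1,3,3-trimethylcyclohexyl]cyclohexa-2,5-dien-1-one
Product: 9 4,4-dimethoxy-2-[(1S)-1,3,3-trimethylcyclohexyl]cyclohex-2-en-1-one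
Conditions: H2 (1 atm), (Ph3P)3RhCl (5 mol %), benzene, rt
Reagents that add atoms: none
Why: Homogeneous rhodium-catalysed hydrogenation should saturate the unsubstituted cis-disubstituted enone double bond and leave the trisubstituted one, which is shielded by the tertiary alkyl group, so that only one allyl system remains for step 9.

Step 7
Reactants: 9 4,4-dimethoxy-2-[(1S)-1,3,3-trimethylcyclohexyl]cyclohex-2-en-1-one
Product: 10 (1S)-4,4-dimethoxy-2-[(1S)-1,3,3-trimethylcyclohexyl]cyclohex-2-en-1-ol
Conditions: (R)-Me-CBS (20 mol %), BH3·SMe2 (0.7 equiv), THF, −30 °C; MeOH, pH 7 buffer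
Reagents that add atoms: none
Why: Corey–Bakshi–Shibata reduction of an α-substituted cyclohexenone, in which the alkenyl arm carrying the tertiary alkyl group is the large substituent, so the (R)-catalyst should give the (1S)-allylic alcohol under reagent control.

Step 8
Reactants: 10 (1S)-4,4-dimethoxy-2-[(1S)-1,3,3-trimethylcyclohexyl]cyclohex-2-en-1-ol
Product: 11 (1S)-4,4-dimethoxy-2-[(1S)-1,3,3-trimethylcyclohexyl]cyclohex-2-en-1-yl propanoate
Conditions: (EtCO)2O (1.5 equiv), Et3N (2 equiv), DMAP (10 mol %), CH2Cl2, 0 °C → rt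
Reagents that add atoms: propanoic anhydride, CCC(=O)OC(=O)CC
Why: DMAP-catalysed acyl transfer to the secondary allylic alcohol under basic conditions that leave the acid-labile ketal and all stereocentres unchanged.

Step 9
Reactants: 11 (1S)-4,4-dimethoxy-2-[(1S)-1,3,3-trimethylcyclohexyl]cyclohex-2-en-1-yl propanoate
Product: 14 (2R)-2-[(1S)-6,6-dimethoxy-2-[(1S)-1,3,3-trimethylcyclohexyl]cyclohex-2-en-1-yl]propanoic acid, via silyl ketene acetal 12 (not isolated), via trimethylsilyl ester 13 (not isolated)
Conditions: LDA (1.3 equiv, commercial solution), THF/DMPU (3:1), −78 °C; TMSCl (1.5 equiv), −78 °C → rt, then 60 °C; H2O, pH 5 buffer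
Reagents that add atoms: chlorotrimethylsilane, C[Si](C)(C)Cl (its silyl group is held by 12 and 13 only and is lost on work-up)
Why: Ireland–Claisen rearrangement, in which the (Z)-silyl ketene acetal formed in THF/DMPU shifts suprafacially from the face of the C–O bond through a chair transition state (a boat would place the silyloxy group over the tertiary alkyl substituent on the central allyl carbon, and the chair of the (E)-isomer would push its methyl group against it), which should set the ring CH as S and the propanoate α-carbon as R while cutting the C4–O bond.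

Step 10
Reactants: 14 (2R)-2-[(1S)-6,6-dimethoxy-2-[(1S)-1,3,3-trimethylcyclohexyl]cyclohex-2-en-1-yl]propanoic acid
Product: 16 (2R)-2-[6-oxo-2-[(1S)-1,3,3-trimethylcyclohexyl]cyclohex-1-en-1-yl]propanoic acid, via deconjugated keto acid 15 (not isolated)
Conditions: 2 M aq. HCl, THF, rt → 40 °C
Reagents that add atoms: water, O
Why: Acid-catalysed ketal hydrolysis unveils the C1 ketone as the β,γ-unsaturated isomer 15, and acid-catalysed enolization toward the allylic α-carbon then moves the double bond into conjugation (C2=C3), erasing the temporary ring stereocentre while the propanoate α-centre and the quaternary centre are not enolized under these conditions.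

Step 11
Reactants: 16 (2R)-2-[6-oxo-2-[(1S)-1,3,3-trimethylcyclohexyl]cyclohex-1-en-1-yl]propanoic acid
Product: 17 trimethylsilyl (2R)-2-[2-[(1S)-1,3,3-trimethylcyclohexyl]-6-(trimethylsilyloxy)cyclohexa-1,5-dien-1-yl]propanoate
Conditions: LDA (2.3 equiv, commercial solution), THF, −78 °C; TMSCl (2.6 equiv), −78 → 0 °C; pentane, filtration under Ar
Reagents that add atoms: chlorotrimethylsilane, C[Si](C)(C)Cl
Why: Kinetic silyl enol ether formation, in which LDA deprotonates the lithium carboxylate of 16 at the α'-methylene and O-silylation gives the cross-conjugated 2-silyloxydiene, the carboxylate shielding the propanoate α-hydrogen so that the (R) centre should not be epimerized.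

Step 12
Reactants: 17 trimethylsilyl (2R)-2-[2-[(1S)-1,3,3-trimethylcyclohexyl]-6-(trimethylsilyloxy)cyclohexa-1,5-dien-1-yl]propanoate
Product: 18 (2R)-2-[(5S)-5-(hydroxymethyl)-6-oxo-2-[(1S)-1,3,3-trimethylcyclohexyl]cyclohex-1-en-1-yl]propanoic acid
Conditions: Sc(OTf)3 (10 mol %), C2-symmetric 6,6'-bis(1-hydroxy-2,2-dimethylpropyl)-2,2'-bipyridine (12 mol %, the enantiomer that delivers 5S), aq. HCHO (35%, 5 equiv), DME/H2O (9:1), −20 °C
Reagents that add atoms: formaldehyde, C=O
Why: Catalytic asymmetric Mukaiyama aldol (hydroxymethylation) of a silicon enolate with aqueous formaldehyde under a chiral scandium–bipyridine complex, which should attack the terminal carbon of the 2-silyloxydiene and set the α'-centre (5S) by catalyst control, the existing stereocentres being too remote to bias the faces.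

Step 13
Reactants: 18 (2R)-2-[(5S)-5-(hydroxymethyl)-6-oxo-2-[(1S)-1,3,3-trimethylcyclohexyl]cyclohex-1-en-1-yl]propanoic acid
Product: 19 (2R)-2-[(5S)-5-[(formyloxy)methyl]-6-oxo-2-[(1S)-1,3,3-trimethylcyclohexyl]cyclohex-1-en-1-yl]propanoic acid
Conditions: acetic formic anhydride (preformed, 1.5 equiv), pyridine (2 equiv), CH2Cl2, −20 → 0 °C; pH 4 aqueous work-up
Reagents that add atoms: acetic formic anhydride, CC(=O)OC=O
Why: O-Formylation of the primary alcohol by the more electrophilic formyl group of the mixed anhydride under cold, weakly basic conditions, which should leave the carboxylic acid (any mixed anhydride is hydrolysed on work-up), the β-acyloxy ketone and the epimerizable α'-centre unchanged.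

**Compound list**
1 | isophorone (3,5,5-trimethylcyclohex-2-en-1-one) | CC1=CC(=O)CC(C)(C)C1 | starting material
2 | (1S)-3,5,5-trimethylcyclohex-2-en-1-ol | O[C@@H]1C=C(C)CC(C)(C)C1 | intermediate
3 | 4-iodoanisole (1-iodo-4-methoxybenzene) | COc1ccc(I)cc1 | starting material
4 | 1-methoxy-4-{[(1S)-3,5,5-trimethylcyclohex-2-en-1-yl]oxy}benzene | COc1ccc(O[C@@H]2C=C(C)CC(C)(C)C2)cc1 | intermediate
5 | 4-methoxy-6-[(1R)-1,5,5-trimethylcyclohex-2-en-1-yl]cyclohexa-2,4-dien-1-one (not isolated; configuration of the ring CH not defined, the centre is lost on enolization) | COC1=CC(C(=O)C=C1)[C@@]2(C)C=CCC(C)(C)C2 | intermediate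
6 | 4-methoxy-2-[(1R)-1,5,5-trimethylcyclohex-2-en-1-yl]phenol | COc1ccc(O)c(c1)[C@@]2(C)C=CCC(C)(C)C2 | intermediate
7 | 4-methoxy-2-[(1S)-1,3,3-trimethylcyclohexyl]phenol | COc1ccc(O)c(c1)[C@@]2(C)CCCC(C)(C)C2 | intermediate
8 | 4,4-dimethoxy-2-[(1S)-1,3,3-trimethylcyclohexyl]cyclohexa-2,5-dien-1-one | COC1(OC)C=CC(=O)C(=C1)[C@@]2(C)CCCC(C)(C)C2 | intermediate
9 | 4,4-dimethoxy-2-[(1S)-1,3,3-trimethylcyclohexyl]cyclohex-2-en-1-one | COC1(OC)CCC(=O)C(=C1)[C@@]2(C)CCCC(C)(C)C2 | intermediate
10 | (1S)-4,4-dimethoxy-2-[(1S)-1,3,3-trimethylcyclohexyl]cyclohex-2-en-1-ol | COC1(OC)CC[C@H](O)C(=C1)[C@@]2(C)CCCC(C)(C)C2 | intermediate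
11 | (1S)-4,4-dimethoxy-2-[(1S)-1,3,3-trimethylcyclohexyl]cyclohex-2-en-1-yl propanoate | COC1(OC)CC[C@H](OC(=O)CC)C(=C1)[C@@]2(C)CCCC(C)(C)C2 | intermediate
12 | (1Z)-1-{[(1S)-4,4-dimethoxy-2-[(1S)-1,3,3-trimethylcyclohexyl]cyclohex-2-en-1-yl]oxy}-1-(trimethylsilyloxy)prop-1-ene (not isolated) | COC1(OC)CC[C@H](O/C(O[Si](C)(C)C)=C/C)C(=C1)[C@@]2(C)CCCC(C)(C)C2 | intermediate
13 | trimethylsilyl (2R)-2-[(1S)-6,6-dimethoxy-2-[(1S)-1,3,3-trimethylcyclohexyl]cyclohex-2-en-1-yl]propanoate (not isolated) | C[C@@H](C(=O)O[Si](C)(C)C)[C@H]1C(=CCCC1(OC)OC)[C@@]2(C)CCCC(C)(C)C2 | intermediate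
14 | (2R)-2-[(1S)-6,6-dimethoxy-2-[(1S)-1,3,3-trimethylcyclohexyl]cyclohex-2-en-1-yl]propanoic acid | C[C@@H](C(=O)O)[C@H]1C(=CCCC1(OC)OC)[C@@]2(C)CCCC(C)(C)C2 | intermediate
15 | (2R)-2-[(1S)-6-oxo-2-[(1S)-1,3,3-trimethylcyclohexyl]cyclohex-2-en-1-yl]propanoic acid (not isolated) | C[C@@H](C(=O)O)[C@H]1C(=CCCC1=O)[C@@]2(C)CCCC(C)(C)C2 | intermediate
16 | (2R)-2-[6-oxo-2-[(1S)-1,3,3-trimethylcyclohexyl]cyclohex-1-en-1-yl]propanoic acid | C[C@@H](C(=O)O)C1=C([C@@]2(C)CCCC(C)(C)C2)CCCC1=O | intermediate
17 | trimethylsilyl (2R)-2-[2-[(1S)-1,3,3-trimethylcyclohexyl]-6-(trimethylsilyloxy)cyclohexa-1,5-dien-1-yl]propanoate | C[C@@H](C(=O)O[Si](C)(C)C)C1=C([C@@]2(C)CCCC(C)(C)C2)CCC=C1O[Si](C)(C)C | intermediate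
18 | (2R)-2-[(5S)-5-(hydroxymethyl)-6-oxo-2-[(1S)-1,3,3-trimethylcyclohexyl]cyclohex-1-en-1-yl]propanoic acid | C[C@@H](C(=O)O)C1=C([C@@]2(C)CCCC(C)(C)C2)CC[C@@H](CO)C1=O | intermediate
19 | (2R)-2-[(5S)-5-[(formyloxy)methyl]-6-oxo-2-[(1S)-1,3,3-trimethylcyclohexyl]cyclohex-1-en-1-yl]propanoic acid | C[C@@H](C(=O)O)C1=C([C@@]2(C)CCCC(C)(C)C2)CC[C@@H](COC=O)C1=O | target

Total step count: 13. Longest linear sequence: 13 steps (from isophorone 1; 4-iodoanisole 3 enters in step 2).

**Steps most likely to fail**

Step 3 (key step). The [3,3] shift has to form a quaternary carbon against the 1,3-diaxial methyl group of the cyclohexene ring. At the temperature needed, thermal elimination of 4-methoxyphenol to a trimethylcyclohexadiene, or ionization to an allyl cation–phenoxide pair with loss of stereochemical fidelity, may compete. The fallback sets out from 1 and returns at 6. Isophorone 1 is reduced with the (S)-CBS catalyst to (1R)-3,5,5-trimethylcyclohex-2-en-1-ol F1, which is acylated with picolinoyl chloride (Et3N, DMAP) to (1R)-3,5,5-trimethylcyclohex-2-en-1-yl pyridine-2-carboxylate F2. Commercial 2-bromo-4-methoxyphenol is protected (MOMCl, i-Pr2NEt) as 2-bromo-4-methoxy-1-(methoxymethoxy)benzene F3 and converted with Mg in THF into [5-methoxy-2-(methoxymethoxy)phenyl]magnesium bromide F4. With CuBr·SMe2, F4 displaces the picolinate of F2 in a picolinate-directed anti-SN2' allylic substitution (known for arylcopper reagents and quaternary carbons) to give 4-methoxy-1-(methoxymethoxy)-2-[(1R)-1,5,5-trimethylcyclohex-2-en-1-yl]benzene F5. Anti attack on the (R)-ester puts the aryl group on the same face as the syn shift from the (S)-ether. HCl in MeOH removes the MOM group and gives 6.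

Step 9. Both neighbours of the receiving carbon are fully substituted, so the shift may be slow enough for the ketene acetal to decompose. A share of (E)-ketene acetal or of a boat pathway would also erode the configuration at the propanoate α-carbon. The fallback sets out from 10 and returns at 14. Alcohol 10 is acetylated (Ac2O, DMAP) to (1S)-4,4-dimethoxy-2-[(1S)-1,3,3-trimethylcyclohexyl]cyclohex-2-en-1-yl acetate F6. Ireland–Claisen rearrangement (LDA, TMSCl, THF, −78 → 60 °C) then runs through the smaller, geometry-free 1-{[(1S)-4,4-dimethoxy-2-[(1S)-1,3,3-trimethylcyclohexyl]cyclohex-2-en-1-yl]oxy}-1-(trimethylsilyloxy)ethene F7 and trimethylsilyl 2-[(1S)-6,6-dimethoxy-2-[(1S)-1,3,3-trimethylcyclohexyl]cyclohex-2-en-1-yl]acetate F8 to 2-[(1S)-6,6-dimethoxy-2-[(1S)-1,3,3-trimethylcyclohexyl]cyclohex-2-en-1-yl]acetic acid F9. F9 is coupled (DCC, DMAP) with (R)-4-benzyl-1,3-oxazolidin-2-one to (4R)-4-benzyl-3-{2-[(1S)-6,6-dimethoxy-2-[(1S)-1,3,3-trimethylcyclohexyl]cyclohex-2-en-1-yl]acetyl}-1,3-oxazolidin-2-one F10. Its sodium (Z)-enolate (NaHMDS, THF, −78 °C) is methylated with MeI anti to the benzyl group to give (4R)-4-benzyl-3-{(2R)-2-[(1S)-6,6-dimethoxy-2-[(1S)-1,3,3-trimethylcyclohexyl]cyclohex-2-en-1-yl]propanoyl}-1,3-oxazolidin-2-one F11. LiOH/H2O2 (THF/H2O, 0 °C) removes the auxiliary and gives 14. The α-centre is then set by the auxiliary and not by the geometry of the sigmatropic transition state.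

Step 12. In the aqueous medium the free carboxylic acid released from the silyl ester may protonate the silyl dienol ether back to 16 faster than the aldol addition. Facial selectivity at the α'-carbon also rests on the catalyst alone. The fallback sets out from 16 and returns at 18. The dianion of 16 (LDA, 2.2 equiv, THF, −78 °C) is treated with monomeric formaldehyde. The lithium enolate aldol gives 18 together with its α'-epimer (2R)-2-[(5R)-5-(hydroxymethyl)-6-oxo-2-[(1S)-1,3,3-trimethylcyclohexyl]cyclohex-1-en-1-yl]propanoic acid F12. The epimers are separated by chromatography, and F12 is re-equilibrated at the α'-carbon (catalytic DBU, CH2Cl2) and separated again.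

Further compounds
F1 | step 3 | (1R)-3,5,5-trimethylcyclohex-2-en-1-ol | O[C@H]1C=C(C)CC(C)(C)C1
F2 | step 3 | (1R)-3,5,5-trimethylcyclohex-2-en-1-yl pyridine-2-carboxylate | O=C(O[C@H]1C=C(C)CC(C)(C)C1)c1ccccn1
F3 | step 3 | 2-bromo-4-methoxy-1-(methoxymethoxy)benzene | COCOc1ccc(OC)cc1Br
F4 | step 3 | [5-methoxy-2-(methoxymethoxy)phenyl]magnesium bromide | COCOc1ccc(OC)cc1[Mg]Br
F5 | step 3 | 4-methoxy-1-(methoxymethoxy)-2-[(1R)-1,5,5-trimethylcyclohex-2-en-1-yl]benzene | COCOc1ccc(OC)cc1[C@@]2(C)C=CCC(C)(C)C2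
F6 | step 9 | (1S)-4,4-dimethoxy-2-[(1S)-1,3,3-trimethylcyclohexyl]cyclohex-2-en-1-yl acetate | COC1(OC)CC[C@H](OC(C)=O)C(=C1)[C@@]2(C)CCCC(C)(C)C2
F7 | step 9 | 1-{[(1S)-4,4-dimethoxy-2-[(1S)-1,3,3-trimethylcyclohexyl]cyclohex-2-en-1-yl]oxy}-1-(trimethylsilyloxy)ethene | COC1(OC)CC[C@H](OC(=C)O[Si](C)(C)C)C(=C1)[C@@]2(C)CCCC(C)(C)C2
F8 | step 9 | trimethylsilyl 2-[(1S)-6,6-dimethoxy-2-[(1S)-1,3,3-trimethylcyclohexyl]cyclohex-2-en-1-yl]acetate | C[Si](C)(C)OC(=O)C[C@H]1C(=CCCC1(OC)OC)[C@@]2(C)CCCC(C)(C)C2
F9 | step 9 | 2-[(1S)-6,6-dimethoxy-2-[(1S)-1,3,3-trimethylcyclohexyl]cyclohex-2-en-1-yl]acetic acid | OC(=O)C[C@H]1C(=CCCC1(OC)OC)[C@@]2(C)CCCC(C)(C)C2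
F10 | step 9 | (4R)-4-benzyl-3-{2-[(1S)-6,6-dimethoxy-2-[(1S)-1,3,3-trimethylcyclohexyl]cyclohex-2-en-1-yl]acetyl}-1,3-oxazolidin-2-one | O=C1OC[C@@H](Cc2ccccc2)N1C(=O)C[C@H]3C(=CCCC3(OC)OC)[C@@]4(C)CCCC(C)(C)C4
F11 | step 9 | (4R)-4-benzyl-3-{(2R)-2-[(1S)-6,6-dimethoxy-2-[(1S)-1,3,3-trimethylcyclohexyl]cyclohex-2-en-1-yl]propanoyl}-1,3-oxazolidin-2-one | O=C1OC[C@@H](Cc2ccccc2)N1C(=O)[C@H](C)[C@H]3C(=CCCC3(OC)OC)[C@@]4(C)CCCC(C)(C)C4
F12 | step 12 | (2R)-2-[(5R)-5-(hydroxymethyl)-6-oxo-2-[(1S)-1,3,3-trimethylcyclohexyl]cyclohex-1-en-1-yl]propanoic acid | C[C@@H](C(=O)O)C1=C([C@@]2(C)CCCC(C)(C)C2)CC[C@H](CO)C1=O
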